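**Retrosynthetic overview**

1. Ring B (the cyclohexene) is closed last, by joining the methyl-bearing alkene carbon to the spiro carbon in a palladium-catalysed dearomative Heck/borylation of a (Z)-alkenyl iodide onto an aromatic furo[3,2-c]pyran-4-one; oxidation of the C–B bond then gives the alcohol.
2. Enabling feature: before this step the spiro carbon is C2 of the furan ring, whose C2=C3 enol ether bond is only weakly aromatic. After insertion palladium sits on C3 with no β-hydrogen (C2 quaternary, C3a sp2), so it can only be intercepted by boron, cis to the new C–C bond.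
3. The alkenyl iodide comes from an aldehyde by iodo-ethylidenation; the furan comes from a terminal alkyne and 4-hydroxy-3-iodo-6-(pyridin-3-yl)-2-pyranone by Sonogashira coupling/5-endo cyclisation; the spiro δ-lactone comes from a temporary fused lactone by translactonisation.
4. Ring A with its four stereocentres comes from (R)-carvone, whose isopropenyl centre relays the rest: formylation/Michael addition sets the quaternary carbon, and a tethered Reformatsky reaction, oxidative enone transposition, 1,4-hydrosilylation and enolate ethynylation set the other two.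
5. Ring order: ring A (bought) → temporary fused lactone → spiro δ-lactone → pyranone (separate fragment) → furan → ring B together with the two dihydrofuran stereocentres (key step).

Key step: step 16

Remark: the carbinol carbon formed in step 5 and the lactol carbon formed in step 9 are not controlled and are erased in steps 6 and 10; they are drawn as the expected cis-fused isomer and as an anomer mixture. All reagents named are taken as commercial.

**Route**

Step 1
Reactants: 1 (R)-(−)-carvone
Product: 2 6-(hydroxymethylene)carvone
Conditions: LiN(i-Pr)2 (1.1 equiv), THF, −78 °C; HCO2CH2CF3, −78 → 0 °C; 1 M HCl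
Reagents that add atoms: 2,2,2-trifluoroethyl formate, O=COCC(F)(F)F
Why: Kinetic deprotonation of the cross-conjugated enone occurs at the α′-CH2 group, and Claisen-type C-formylation of this enolate with the activated formate is driven by formation of the chelated β-keto aldehyde enolate, with no new stereocentre and the isopropenyl-bearing centre untouched.

Step 2
Reactants: 2 6-(hydroxymethylene)carvone
Product: 3 formyl keto ester
Conditions: tert-butyl acrylate (2 equiv), DBU (0.1 equiv), MeCN, 0 °C → rt
Reagents that add atoms: tert-butyl acrylate, C=CC(=O)OC(C)(C)C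
Why: Base-catalysed Michael addition of the doubly activated formyl ketone creates the quaternary carbon, the acrylate approaching the planar enolate anti to the neighbouring isopropenyl group (held pseudoaxial by allylic strain with the exocyclic enol), so that the propanoate chain ends trans and the formyl group cis to isopropenyl.

Step 3
Reactants: 3 formyl keto ester
Product: 4 hydroxymethyl keto ester
Conditions: NaBH4 (0.3 equiv), MeOH/CH2Cl2 1:1, −78 °C; aqueous NH4Cl
Reagents that add atoms: none
Why: Chemoselective borohydride reduction, in which the aldehyde reacts far faster at −78 °C than the conjugated ketone or the tert-butyl ester, and the tert-butyl ester keeps the new neopentyl alcohol from lactonising; no stereocentre is formed.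

Step 4
Reactants: 4 hydroxymethyl keto ester
Product: 5 bromoacetate
Conditions: BrCH2COBr (1.2 equiv), pyridine (1.5 equiv), CH2Cl2, 0 °C
Reagents that add atoms: bromoacetyl bromide, O=C(Br)CBr
Why: Standard O-acylation of a primary alcohol by an acyl bromide with pyridine attaches the two-carbon nucleophile precursor to the CH2O arm as a tether; no stereocentre is formed.

Step 5
Reactants: 5 bromoacetate
Product: 6 fused hydroxy lactone
Conditions: SmI2 (2.2 equiv, 0.1 M in THF), THF, −78 °C; aqueous NH4Cl
Reagents that add atoms: none
Why: Intramolecular samarium Reformatsky reaction, in which SmI2 reduces the α-bromo ester to a trivalent samarium enolate that adds to the neighbouring ketone through a six-membered chelate to give the β-hydroxy δ-lactone, the tether delivering the CH2 group cis to the CH2O arm at a carbinol centre that is erased in step 6.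

Step 6
Reactants: 6 fused hydroxy lactone
Product: 7 transposed enone lactone
Conditions: [C5H5NH][CrO3Cl] (pyridinium chlorochromate, 2.5 equiv), 4 Å molecular sieves, CH2Cl2, rt
Reagents that add atoms: pyridinium chlorochromate, [O-][Cr](=O)(=O)Cl.c1cc[nH+]cc1
Why: Dauben–Babler oxidative 1,3-transposition, in which the tertiary allylic chromate ester undergoes a [3,3] shift and oxidation to the transposed enone, so that the carbonyl sits next to the methyl-bearing carbon and the lactone-bearing carbon becomes the β-carbon while the carbinol stereocentre disappears.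

Step 7
Reactants: 7 transposed enone lactone
Product: 9 ethynyl ketone, via triethylsilyl enol ether 8 (not isolated)
Conditions: RhCl(PPh3)3 (2 mol%), Et3SiH (1.5 equiv), toluene, 60 °C; evaporate; then TMS-EBX (1.4 equiv), Bu4NF (2.5 equiv), THF, −78 °C → rt; aqueous NH4Cl
Reagents that add atoms: triethylsilane, CC[SiH](CC)CC (silicon stays in 8 only); 1-[(trimethylsilyl)ethynyl]-1,2-benziodoxol-3(1H)-one (TMS-EBX), C[Si](C)(C)C#CI1OC(=O)c2ccccc12
Why: Rhodium-catalysed 1,4-hydrosilylation should deliver hydride to the β-carbon from the face opposite the pseudoaxial CH2O arm of the neighbouring quaternary carbon (cis-fused lactone) and give the tetrasubstituted silyl enol ether regiospecifically, and fluoride-triggered electrophilic α-ethynylation of the derived enolate with the ethynylbenziodoxolone then creates the methyl/ethynyl quaternary carbon from the same open face, trans to the lactone CH2 and anti to the 1,3-related axial CH2O group.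

Step 8
Reactants: 9 ethynyl ketone
Product: 11 ethynyl lactone, via tosylhydrazone 10 (not isolated)
Conditions: TsNHNH2 (1.3 equiv), pyridinium p-toluenesulfonate (cat.), MeOH, 60 °C; evaporate; then catecholborane (2 equiv), CHCl3, 0 °C; NaOAc·3H2O, 60 °C
Reagents that add atoms: p-toluenesulfonohydrazide, Cc1ccc(cc1)S(=O)(=O)NN (its atoms stay in 10 only)
Why: Caglioti-type reductive deoxygenation, in which the tosylhydrazone is hydroborated by catecholborane and acetate-induced loss of sulfinate and N2 from the resulting diazene replaces C=O by CH2 under conditions that spare the lactone, the tert-butyl ester, the alkyne and the isopropenyl group, with no stereocentre affected.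

Step 9
Reactants: 11 ethynyl lactone
Product: 12 lactol
Conditions: i-Bu2AlH (1.1 equiv), CH2Cl2, −78 °C; aqueous work-up
Reagents that add atoms: none
Why: Partial hydride reduction, in which i-Bu2AlH adds once to the δ-lactone and the tetrahedral aluminium alkoxide survives until work-up while the hindered tert-butyl ester is not touched, so that the lactone stops at the lactol as an inconsequential anomer mixture.

Step 10
Reactants: 12 lactol
Product: 14 alkynyl aldehyde spirolactone, via lactol acid 13 (not isolated)
Conditions: CF3CO2H/CH2Cl2 1:9, 0 °C → rt; then 4 Å molecular sieves, rt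
Reagents that add atoms: none
Why: Acidolysis of the tert-butyl ester frees the propanoic acid, and the lactol, through its open hydroxy aldehyde form, passes its neopentyl oxygen to this acid in an acid-catalysed lactonisation (translactonisation) that builds the spiro δ-lactone and releases the aldehyde without touching any stereocentre.

Step 11
Reactants: 15 2,2,6-trimethyl-4H-1,3-dioxin-4-one; 16 nicotinoyl chloride hydrochloride
Product: 17 keto dioxinone
Conditions: LiN(SiMe3)2 (3.2 equiv), THF, −78 → 0 °C; 1 M HCl to pH 6
Reagents that add atoms: none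
Why: Vinylogous Claisen condensation, in which the lithium dienolate of the dioxinone is acylated at its γ-carbon by the acid chloride, the extra base covering the hydrochloride and the acidic product.

Step 12
Reactants: 17 keto dioxinone
Product: 18 4-hydroxy-6-(pyridin-3-yl)-2H-pyran-2-one
Conditions: toluene, 110 °C
Reagents that add atoms: none
Why: Thermal retro-[4+2] loss of acetone gives an acylketene that is trapped by the enol of the neighbouring ketone to close the 4-hydroxy-2-pyranone.

Step 13
Reactants: 18 4-hydroxy-6-(pyridin-3-yl)-2H-pyran-2-one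
Product: 19 4-hydroxy-3-iodo-6-(pyridin-3-yl)-2H-pyran-2-one
Conditions: N-iodosuccinimide (1.05 equiv), MeCN, rt
Reagents that add atoms: N-iodosuccinimide, O=C1CCC(=O)N1I
Why: Electrophilic iodination of the enolic hydroxypyranone occurs at C3, the position activated by both the hydroxyl group and the ring oxygen.

Step 14
Reactants: 14 alkynyl aldehyde spirolactone; 19 4-hydroxy-3-iodo-6-(pyridin-3-yl)-2H-pyran-2-one
Product: 21 furopyranone aldehyde, via alkynyl hydroxypyranone 20 (not isolated)
Conditions: PdCl2(PPh3)2 (5 mol%), CuI (10 mol%), Et3N (3 equiv), DMF, 60 °C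
Reagents that add atoms: none
Why: Sonogashira coupling of the terminal alkyne with the 3-iodopyranone is followed in the same pot by copper- and base-assisted 5-endo-dig attack of the 4-oxygen on the alkyne (Castro–Stephens-type heteroannulation), which gives the 2-substituted furo[3,2-c]pyran-4-one under non-acidic conditions that leave the aldehyde alone.

Step 15
Reactants: 21 furopyranone aldehyde
Product: 22 (Z)-alkenyl iodide
Conditions: [Ph3PEt]I (3 equiv), n-BuLi, THF, rt; I2, −78 °C; NaN(SiMe3)2, −20 °C; then 21, −78 → −20 °C
Reagents that add atoms: ethyltriphenylphosphonium iodide, CC[P+](c1ccccc1)(c1ccccc1)c1ccccc1.[I-]; iodine, I-I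
Why: Stork–Zhao-type Wittig olefination with the α-iodoethylidene ylide converts the aldehyde into the trisubstituted (Z)-alkenyl iodide, the kinetically formed cis-oxaphosphetane placing iodine cis to the ring-bearing CH2 group as the later ring closure requires.

Step 16
Reactants: 22 (Z)-alkenyl iodide
Product: 24 target CNP0126103.3, via pinacol boronate 23 (not isolated)
Conditions: Pd(OAc)2 (10 mol%), P(o-tol)3 (20 mol%), B2pin2 (1.5 equiv, slow addition), KOAc (3 equiv), 1,4-dioxane, 80 °C; then NaBO3·4H2O (5 equiv), THF/H2O, rt
Reagents that add atoms: bis(pinacolato)diboron, CC1(C)OB(OC1(C)C)B1OC(C)(C)C(C)(C)O1 (boron stays in 23 only); sodium perborate tetrahydrate, [Na+].[O-]OB=O.O.O.O.O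
Why: Proposed new method: zerovalent palladium inserts into the C–I bond of 22, and the (Z)-alkenylpalladium iodide adds across the C2=C3 bond of the furo[3,2-c]pyran-4-one in a syn migratory insertion that forms the ring-closing bond between the methyl-bearing alkene carbon and furan C2 and leaves palladium on C3, where it has no β-hydrogen (C2 is quaternary, C3a is sp2) and waits as a pyranone-stabilised π-benzyl-type species for acetate-assisted transmetalation with B2pin2 and stereoretentive C–B reductive elimination to 23, which NaBO3 then oxidises with retention. The closest known reaction type is the palladium-catalysed intramolecular dearomative Heck/borylation (arylborylation) of N-acylindoles, together with dearomative Heck spirocyclisations onto tethered furans and benzofurans; new are the alkenyl iodide, the pyranone-fused furan and the carbocyclic six-membered ring. Ring B is closed in the 6-exo-trig mode onto the tether-bearing furan carbon, which is feasible because this C2=C3 bond is an enol ether of low aromatic stabilisation and its saturation leaves an intact 4-alkoxy-2-pyranone. The spiro carbon is set by substrate control from ring A: the two trans-diequatorial arms allow only a chair-like transition state fused trans to the ring A chair, in which furan C3 must lie in the plane of the Pd–C bond and so takes the pseudoaxial site anti to the axial methyl group, while the ring oxygen takes the pseudoequatorial site beside the alkene methyl group. The carbinol carbon is set by the mechanism, because syn insertion places palladium, then boron, then oxygen cis to the new C–C bond. The step needs insertion to be faster than direct borylation of the alkenylpalladium and than Heck reaction at the isopropenyl group, which is secured by the proximity of the furan in the six-membered closure, by slow addition of B2pin2 and by the remote position of the isopropenyl group, which could react only through a seven-membered closure.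

**Compound list**

1 | (R)-(−)-carvone, (5R)-2-methyl-5-(prop-1-en-2-yl)cyclohex-2-en-1-one | C=C(C)[C@@H]1CC=C(C)C(=O)C1 | starting material
2 | 6-(hydroxymethylene)carvone: (Z)-6-(hydroxymethylene)-2-methyl-5-(prop-1-en-2-yl)cyclohex-2-en-1-one, hydrogen-bonded enol, isopropenyl centre as in 1 | C=C(C)[C@@H]1CC=C(C)C(=O)/C1=C\O | intermediate
3 | tert-butyl 3-[1-formyl-3-methyl-2-oxo-6-(prop-1-en-2-yl)cyclohex-3-en-1-yl]propanoate, formyl cis and propanoate chain trans to isopropenyl | C=C(C)[C@@H]1CC=C(C)C(=O)[C@@]1(C=O)CCC(=O)OC(C)(C)C | intermediate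
4 | tert-butyl 3-[1-(hydroxymethyl)-3-methyl-2-oxo-6-(prop-1-en-2-yl)cyclohex-3-en-1-yl]propanoate, CH2OH cis to isopropenyl | C=C(C)[C@@H]1CC=C(C)C(=O)[C@@]1(CO)CCC(=O)OC(C)(C)C | intermediate
5 | tert-butyl 3-[1-[(2-bromoacetoxy)methyl]-3-methyl-2-oxo-6-(prop-1-en-2-yl)cyclohex-3-en-1-yl]propanoate | C=C(C)[C@@H]1CC=C(C)C(=O)[C@@]1(COC(=O)CBr)CCC(=O)OC(C)(C)C | intermediate
6 | tert-butyl 3-[4a-hydroxy-5-methyl-3-oxo-8-(prop-1-en-2-yl)-3,4,4a,7,8,8a-hexahydro-1H-isochromen-8a-yl]propanoate, cis-fused, 4a-OH cis to the 8a chain, isopropenyl trans to the 8a chain | C=C(C)[C@@H]1CC=C(C)[C@]2(O)CC(=O)OC[C@]12CCC(=O)OC(C)(C)C | intermediate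
7 | tert-butyl 3-[5-methyl-3,6-dioxo-8-(prop-1-en-2-yl)-3,4,6,7,8,8a-hexahydro-1H-isochromen-8a-yl]propanoate | C=C(C)[C@@H]1CC(=O)C(C)=C2CC(=O)OC[C@]12CCC(=O)OC(C)(C)C | intermediate
8 | tert-butyl 3-[5-methyl-3-oxo-8-(prop-1-en-2-yl)-6-(triethylsilyloxy)-3,4,4a,7,8,8a-hexahydro-1H-isochromen-8a-yl]propanoate, 4a-H cis to the 8a chain | C=C(C)[C@@H]1CC(O[Si](CC)(CC)CC)=C(C)[C@@H]2CC(=O)OC[C@]12CCC(=O)OC(C)(C)C | intermediate
9 | tert-butyl 3-[5-ethynyl-5-methyl-3,6-dioxo-8-(prop-1-en-2-yl)octahydro-1H-isochromen-8a-yl]propanoate, ethynyl cis to 4a-H and to the 8a chain, 5-methyl cis to the ring CH2O | C=C(C)[C@@H]1CC(=O)[C@](C#C)(C)[C@@H]2CC(=O)OC[C@]12CCC(=O)OC(C)(C)C | intermediate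
10 | 6-(p-toluenesulfonylhydrazone) of 9 | C=C(C)[C@@H]1C/C(=N\NS(=O)(=O)c3ccc(C)cc3)[C@](C#C)(C)[C@@H]2CC(=O)OC[C@]12CCC(=O)OC(C)(C)C | intermediate
11 | tert-butyl 3-[5-ethynyl-5-methyl-3-oxo-8-(prop-1-en-2-yl)octahydro-1H-isochromen-8a-yl]propanoate, configuration as in 9 | C=C(C)[C@@H]1CC[C@](C#C)(C)[C@@H]2CC(=O)OC[C@]12CCC(=O)OC(C)(C)C | intermediate
12 | tert-butyl 3-[5-ethynyl-3-hydroxy-5-methyl-8-(prop-1-en-2-yl)octahydro-1H-isochromen-8a-yl]propanoate, anomer mixture | C=C(C)[C@@H]1CC[C@](C#C)(C)[C@@H]2CC(O)OC[C@]12CCC(=O)OC(C)(C)C | intermediate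
13 | 3-[5-ethynyl-3-hydroxy-5-methyl-8-(prop-1-en-2-yl)octahydro-1H-isochromen-8a-yl]propanoic acid, anomer mixture | C=C(C)[C@@H]1CC[C@](C#C)(C)[C@@H]2CC(O)OC[C@]12CCC(=O)O | intermediate
14 | 2-[10-ethynyl-10-methyl-3-oxo-7-(prop-1-en-2-yl)-2-oxaspiro[5.5]undecan-11-yl]acetaldehyde; isopropenyl, CH2CHO and 10-methyl on the face of the lactone CH2O, ethynyl on the opposite face | C=C(C)[C@@H]1CC[C@](C#C)(C)[C@H](CC=O)[C@@]12CCC(=O)OC2 | intermediate
15 | 2,2,6-trimethyl-4H-1,3-dioxin-4-one | CC1=CC(=O)OC(C)(C)O1 | starting material
16 | nicotinoyl chloride hydrochloride | O=C(Cl)c1cccnc1.Cl | starting material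
17 | 2,2-dimethyl-6-[2-oxo-2-(pyridin-3-yl)ethyl]-4H-1,3-dioxin-4-one | CC1(C)OC(=O)C=C(CC(=O)c2cccnc2)O1 | intermediate
18 | 4-hydroxy-6-(pyridin-3-yl)-2H-pyran-2-one | O=c1cc(O)cc(-c2cccnc2)o1 | intermediate
19 | 4-hydroxy-3-iodo-6-(pyridin-3-yl)-2H-pyran-2-one | O=c1oc(-c2cccnc2)cc(O)c1I | intermediate
20 | 2-[10-[[4-hydroxy-2-oxo-6-(pyridin-3-yl)-2H-pyran-3-yl]ethynyl]-10-methyl-3-oxo-7-(prop-1-en-2-yl)-2-oxaspiro[5.5]undecan-11-yl]acetaldehyde | C=C(C)[C@@H]1CC[C@](C#Cc3c(O)cc(-c4cccnc4)oc3=O)(C)[C@H](CC=O)[C@@]12CCC(=O)OC2 | intermediate
21 | 2-[10-methyl-3-oxo-10-[4-oxo-6-(pyridin-3-yl)-4H-furo[3,2-c]pyran-2-yl]-7-(prop-1-en-2-yl)-2-oxaspiro[5.5]undecan-11-yl]acetaldehyde, configuration as in 14 with the furopyranone in place of ethynyl | C=C(C)[C@@H]1CC[C@](c3cc4c(o3)cc(-c5cccnc5)oc4=O)(C)[C@H](CC=O)[C@@]12CCC(=O)OC2 | intermediate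
22 | 11-[(2Z)-3-iodobut-2-en-1-yl]-10-methyl-10-[4-oxo-6-(pyridin-3-yl)-4H-furo[3,2-c]pyran-2-yl]-7-(prop-1-en-2-yl)-2-oxaspiro[5.5]undecan-3-one | C=C(C)[C@@H]1CC[C@](c3cc4c(o3)cc(-c5cccnc5)oc4=O)(C)[C@H](C/C=C(\I)C)[C@@]12CCC(=O)OC2 | intermediate
23 | pinacol boronate of the target: 4,4,5,5-tetramethyl-1,3,2-dioxaborolan-2-yl in place of the hydroxyl group, same configuration, boron cis to the alkene carbon on the dihydrofuran | C=C(C)[C@@H]1CC[C@]2(C)[C@H](CC=C(C)[C@@]23Oc2cc(-c4cccnc4)oc(=O)c2[C@@H]3B4OC(C)(C)C(C)(C)O4)[C@@]12CCC(=O)OC2 | intermediate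
24 | CNP0126103.3 | C=C(C)[C@@H]1CC[C@]2(C)[C@H](CC=C(C)[C@@]23Oc2cc(-c4cccnc4)oc(=O)c2[C@@H]3O)[C@@]12CCC(=O)OC2 | target

**Step count and risks**

Total steps: 16. Longest linear sequence: 13 steps (steps 1–10 and 14–16, from 1); the pyranone fragment takes steps 11–13.

Steps most likely to fail:

1. Step 16 (proposed new method). What may go wrong: the alkenylpalladium intermediate is borylated before it inserts into the furan, or insertion occurs without facial control at the spiro carbon. Fallback (known radical chemistry instead of palladium): from 22, an oxygenative radical cyclisation with Bu3SnH (slow addition) and Et3B under dry air in toluene should generate the alkenyl radical, which closes 6-exo onto furan C2. The pyranone-stabilised C3 radical should be trapped by O2 on the face away from the quaternary ring A carbon to give the hydroperoxide F1, and reduction with PPh3 returns to the route at 24.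

2. Step 7. What may go wrong: hydride transfer to the fully substituted β-carbon is slow or goes 1,2, so that the regiodefined enol ether does not form. Fallback (electron transfer instead of metal hydride): from 7, SmI2/HMPA/t-BuOH in THF should reduce the enone to the saturated keto lactone F2 (ring-fusion hydrogen from the open face, epimers at the methyl-bearing carbon). Me3SiCl/Et3N in DMF at 80 °C should then give the more substituted trimethylsilyl enol ether F3 under equilibrating conditions, and the ethynylation of step 7 (TMS-EBX, Bu4NF) returns to the route at 9.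

3. Step 14. What may go wrong: copper is sequestered by the acidic hydroxypyranone so that the coupling stalls, or the coupled alkyne closes through the lactone carbonyl oxygen to the isomeric furo[2,3-b]pyran-4-one. Fallback (stepwise electrophilic cyclisation with the nucleophilic oxygen fixed): from 19, Me3SiCHN2 should give 3-iodo-4-methoxy-6-(pyridin-3-yl)-2H-pyran-2-one F4, and Sonogashira coupling with 14 should give the alkynyl methoxypyranone F5. I2/NaHCO3 should close the furan 5-endo through the methoxy oxygen, with loss of iodomethane, to the 3-iodofuropyranone F6; Pd(OAc)2/PPh3 with HCO2H and Et3N removes the iodine and returns to the route at 21.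

**Further compounds**

F1 | step 16 | hydroperoxide of the target (OOH in place of OH, same configuration) | C=C(C)[C@@H]1CC[C@]2(C)[C@H](CC=C(C)[C@@]23Oc2cc(-c4cccnc4)oc(=O)c2[C@@H]3OO)[C@@]12CCC(=O)OC2
F2 | step 7 | tert-butyl 3-[5-methyl-3,6-dioxo-8-(prop-1-en-2-yl)octahydro-1H-isochromen-8a-yl]propanoate, cis-fused, epimers at C5 | C=C(C)[C@@H]1CC(=O)C(C)[C@@H]2CC(=O)OC[C@]12CCC(=O)OC(C)(C)C
F3 | step 7 | trimethylsilyl analogue of 8 | C=C(C)[C@@H]1CC(O[Si](C)(C)C)=C(C)[C@@H]2CC(=O)OC[C@]12CCC(=O)OC(C)(C)C
F4 | step 14 | 3-iodo-4-methoxy-6-(pyridin-3-yl)-2H-pyran-2-one | COc1cc(-c2cccnc2)oc(=O)c1I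
F5 | step 14 | 4-O-methyl ether of 20 | C=C(C)[C@@H]1CC[C@](C#Cc3c(OC)cc(-c4cccnc4)oc3=O)(C)[C@H](CC=O)[C@@]12CCC(=O)OC2
F6 | step 14 | 3-iodo derivative of 21 (iodine on furan C3) | C=C(C)[C@@H]1CC[C@](c3oc4cc(-c5cccnc5)oc(=O)c4c3I)(C)[C@H](CC=O)[C@@]12CCC(=O)OC2
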